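**Plan**

- Retrosynthesis: remove thirteen O-benzyl groups; in the fisetinidol unit on C8 of the catechin core cut C4–C4a of ring C (the bond made last), then C4–C8; in the unit on C6 cut C4–C6 and C4–C4a. Both units fall back on one open-chain aldehyde, ArA–O–CH(ArB)–CH(OBn)–CHO, and the core on 8-bromo-penta-O-benzylcatechin.
- Enabling feature: C4 of each upper unit is a diarylmethine between catechin ring A (C8 and C6 are each flanked ortho/para by the oxygens on C5, C7 and C8a) and the resorcinol-type ring A of fisetinidol, whose C4a lies para to O7 and ortho to O1. A C4 cation carried by the catechin ring can therefore be captured by C4a to close ring C.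
- Forward: aldehyde (steps 1–7); catechin is benzylated and brominated at C8 (steps 8–10); one equivalent of aldehyde builds the C6 unit, closing its ring C (step 11); the bromine is exchanged for lithium and added to a second equivalent of aldehyde (step 12); Friedel–Crafts cycloalkylation closes the last ring (step 13); hydrogenolysis (step 14).
- Stereochemistry: C2/C3 of the core come from (+)-catechin; C2/C3 of both fisetinidol units from one Sharpless asymmetric epoxidation followed by invertive phenoxide opening; C4 of each unit by induction from C3 and C2 (3,4-trans, all substituents equatorial).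

Key step: step 13

Assumption: the carbinol made in step 12 is carried on as the mixture of both epimers at the carbinol carbon, because that centre becomes trigonal in step 13; the excess bromide used in step 11 is recovered.

**Route**

Step 1
Reactants: 1 3,4-bis(benzyloxy)benzaldehyde
Product: 2 ethyl (E)-3-[3,4-bis(benzyloxy)phenyl]prop-2-enoate
Conditions: Ph3P=CHCO2Et (1.2 equiv), toluene, 90 °C
Reagents that add atoms: ethyl (triphenylphosphoranylidene)acetate, CCOC(=O)C=P(c1ccccc1)(c1ccccc1)c1ccccc1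
Why: Wittig olefination with a stabilised ylide should give the (E)-cinnamate.

Step 2
Reactants: 2 ethyl (E)-3-[3,4-bis(benzyloxy)phenyl]prop-2-enoate
Product: 3 (E)-3-[3,4-bis(benzyloxy)phenyl]prop-2-en-1-ol
Conditions: i-Bu2AlH (2.2 equiv), CH2Cl2, −78 to 0 °C; aqueous potassium sodium tartrate work-up
Reagents that add atoms: none
Why: 1,2-reduction of the conjugated ester by the aluminium hydride should give the allylic alcohol and leave the benzyl ethers and the alkene untouched.

Step 3
Reactants: 3 (E)-3-[3,4-bis(benzyloxy)phenyl]prop-2-en-1-ol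
Product: 4 [(2S,3S)-3-[3,4-bis(benzyloxy)phenyl]oxiran-2-yl]methanol
Conditions: Ti(OiPr)4 (10 mol%), L-(+)-diisopropyl tartrate (12 mol%), t-BuOOH (2 equiv), 4 Å MS, CH2Cl2, −25 °C; aqueous NaOH/NaCl work-up, product used without chromatography
Reagents that add atoms: tert-butyl hydroperoxide, CC(C)(C)OO
Why: Sharpless asymmetric epoxidation of an (E)-allylic alcohol with the L-(+)-tartrate ligand should deliver oxygen to the face that gives the (2S,3S)-trans-epoxy alcohol, which fixes the future C2 and C3 of both fisetinidol units; the non-acidic work-up allows for the acid-lability of this electron-rich aryl epoxide.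

Step 4
Reactants: 4 [(2S,3S)-3-[3,4-bis(benzyloxy)phenyl]oxiran-2-yl]methanol; 5 3-(benzyloxy)phenol
Product: 6 (2S,3R)-3-[3-(benzyloxy)phenoxy]-3-[3,4-bis(benzyloxy)phenyl]propane-1,2-diol
Conditions: 5 (1.5 equiv), NaOH (1.5 equiv), H2O/1,4-dioxane, 70 °C
Reagents that add atoms: none
Why: SN2 opening of the epoxide by phenoxide at the benzylic carbon (Williamson-type ether formation) should proceed with inversion there, creating the O1–C2 bond with the (R) configuration while the carbinol centre (future C3) keeps its configuration.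

Step 5
Reactants: 6 (2S,3R)-3-[3-(benzyloxy)phenoxy]-3-[3,4-bis(benzyloxy)phenyl]propane-1,2-diol
Product: 7 (4S)-4-[(R)-[3-(benzyloxy)phenoxy][3,4-bis(benzyloxy)phenyl]methyl]-2-phenyl-1,3-dioxolane (both acetal epimers)
Conditions: PhCH(OMe)2 (1.5 equiv), PPTS (5 mol%), CH2Cl2, rt
Reagents that add atoms: benzaldehyde dimethyl acetal, COC(OC)c1ccccc1
Why: Acid-catalysed transacetalisation should tie the 1,2-diol up as the benzylidene acetal under conditions too mild to ionise the benzylic aryl ether; the acetal centre is of no consequence.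

Step 6
Reactants: 7 (4S)-4-[(R)-[3-(benzyloxy)phenoxy][3,4-bis(benzyloxy)phenyl]methyl]-2-phenyl-1,3-dioxolane
Product: 8 (2S,3R)-2-(benzyloxy)-3-[3-(benzyloxy)phenoxy]-3-[3,4-bis(benzyloxy)phenyl]propan-1-ol
Conditions: i-Bu2AlH (3 equiv), CH2Cl2, −78 to 0 °C; aqueous potassium sodium tartrate work-up
Reagents that add atoms: none
Why: Regioselective reductive opening of a benzylidene acetal: aluminium should bind the less hindered primary oxygen, so that hydride delivery leaves the benzyl group on the secondary oxygen and frees the primary alcohol.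

Step 7
Reactants: 8 (2S,3R)-2-(benzyloxy)-3-[3-(benzyloxy)phenoxy]-3-[3,4-bis(benzyloxy)phenyl]propan-1-ol
Product: 9 (2R,3R)-2-(benzyloxy)-3-[3-(benzyloxy)phenoxy]-3-[3,4-bis(benzyloxy)phenyl]propanal
Conditions: TEMPO (10 mol%), PhI(OAc)2 (1.2 equiv), CH2Cl2, rt; used directly
Reagents that add atoms: none
Why: Oxoammonium-catalysed oxidation of the primary alcohol should stop at the aldehyde and is mild enough not to epimerise the alpha-benzyloxy centre (the descriptor changes from S to R only through the priority rules).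

Step 8
Reactants: 10 (+)-catechin, (2R,3S)-2-(3,4-dihydroxyphenyl)chroman-3,5,7-triol
Product: 11 (2R,3S)-5,7-bis(benzyloxy)-2-[3,4-bis(benzyloxy)phenyl]chroman-3-ol
Conditions: BnBr (4.4 equiv), K2CO3 (4.4 equiv), DMF, 0 °C to rt, argon
Reagents that add atoms: benzyl bromide, BrCc1ccccc1
Why: Williamson etherification in which carbonate deprotonates only the four phenols, so that the secondary alcohol stays free and the chiral-pool stereocentres C2 and C3 are untouched.

Step 9
Reactants: 11 (2R,3S)-5,7-bis(benzyloxy)-2-[3,4-bis(benzyloxy)phenyl]chroman-3-ol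
Product: 12 (2R,3S)-3,5,7-tris(benzyloxy)-2-[3,4-bis(benzyloxy)phenyl]chroman
Conditions: NaH (1.5 equiv), BnBr (1.5 equiv), n-Bu4NI (cat.), THF/DMF, 0 °C to rt
Reagents that add atoms: benzyl bromide, BrCc1ccccc1
Why: Williamson etherification of the remaining secondary alcohol should remove the only acidic proton before the later lithiation.

Step 10
Reactants: 12 (2R,3S)-3,5,7-tris(benzyloxy)-2-[3,4-bis(benzyloxy)phenyl]chroman
Product: 13 (2R,3S)-3,5,7-tris(benzyloxy)-2-[3,4-bis(benzyloxy)phenyl]-8-bromochroman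
Conditions: NBS (1.05 equiv), CH2Cl2, −78 °C to rt
Reagents that add atoms: N-bromosuccinimide, O=C1CCC(=O)N1Br
Why: Electrophilic aromatic bromination should take place once, at C8, the more reactive of the two free positions of the benzylated ring A; the bromine blocks C8 in step 11 and is the lithiation handle in step 12.

Step 11
Reactants: 9 (2R,3R)-2-(benzyloxy)-3-[3-(benzyloxy)phenoxy]-3-[3,4-bis(benzyloxy)phenyl]propanal; 13 (2R,3S)-3,5,7-tris(benzyloxy)-2-[3,4-bis(benzyloxy)phenyl]-8-bromochroman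
Product: 15 8-bromo-6-[(2R,3S,4S)-3,7-bis(benzyloxy)-2-[3,4-bis(benzyloxy)phenyl]chroman-4-yl] derivative of 12 (nona-O-benzyl 8-bromo-fisetinidol-(4α→6)-catechin), via flavan-4-ol 14 (not isolated)
Conditions: 13 (3 equiv), Me3SiOTf (0.2 equiv), 4 Å MS, CH2Cl2, −78 to −30 °C; Et3N quench
Reagents that add atoms: none
Why: Tandem Friedel–Crafts hydroxyalkylation and Friedel–Crafts arylation, in which the activated aldehyde should be attacked by its own aryl ether at the carbon para to the benzyloxy group to give the flavan-4-ol, whose C4 cation (stabilised by O7 and O1) is captured by C6, the only free ring-A position of 13, anti to the C3 benzyloxy group to set the 3,4-trans (4α, 4S) centre; the other order of the two bond formations would lead to the same product.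

Step 12
Reactants: 15 nona-O-benzyl 8-bromo-fisetinidol-(4α→6)-catechin; 9 (2R,3R)-2-(benzyloxy)-3-[3-(benzyloxy)phenoxy]-3-[3,4-bis(benzyloxy)phenyl]propanal
Product: 17 8-[(1RS,2S,3R)-2-(benzyloxy)-3-[3-(benzyloxy)phenoxy]-3-[3,4-bis(benzyloxy)phenyl]-1-hydroxypropyl] analogue of 15 (carbinol in place of bromine), via aryllithium 16 (not isolated)
Conditions: t-BuLi (2.1 equiv), THF, −78 °C, 10 min; then 9 (1.5 equiv), −78 °C; H2O quench; chromatography on Et3N-deactivated silica
Reagents that add atoms: none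
Why: Bromine–lithium exchange followed by 1,2-addition of the aryllithium to the aldehyde should make the C4–C8 bond; the configuration of the new carbinol centre does not matter because it is planarised in step 13.

Step 13
Reactants: 17 carbinol (both epimers at the carbinol carbon)
Product: 18 trideca-O-benzyl ether of the target (all-trans fisetinidol units on C6 and C8 of penta-O-benzylcatechin)
Conditions: BF3·OEt2 (0.2 equiv), 4 Å MS, CH2Cl2, −78 to −30 °C; Et3N quench
Reagents that add atoms: none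
Why: The acid ionises the carbinol to a C4 cation delocalised into catechin ring A (oxygens on C7 and C8a ortho and on C5 para to C8), the tethered 3-benzyloxyphenyl ether attacks it through the carbon para to its benzyloxy group, which becomes C4a, and loss of a proton restores the arene. The closest known reaction type is the intramolecular Friedel–Crafts alkylation of aryl 3-aryl-3-hydroxypropyl ethers to 4-arylchromans. The one ring closed, the six-membered ring C, forms through the C4–C4a bond in a 6-exo-trig attack on the cationic carbon, with the arene bond C4a–C8a inside the new ring. The new stereocentre C4 is controlled by C2 and C3: in the chair-like transition state the C2 aryl and C3 benzyloxy groups lie equatorial and the catechin ring on the trigonal C4 takes the equatorial site, so that both carbinol epimers should converge on the 3,4-trans, 2,4-cis (4S) product. The step needs ionisation at C4 in preference to the benzylic C2–O1 ether and the existing interflavan bond, which the much greater stabilisation of a 2,4,6-trioxygenated benzyl cation and catalytic acid at low temperature secure. It also needs attack by the ring-A carbon para to oxygen and not by the carbon between the two oxygens or by ring B, which sterics, the double oxygen activation and the six- against five-membered transition state secure.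

Step 14
Reactants: 18 trideca-O-benzyl ether of the target
Product: 19 fisetinidol-(4α→8)-[fisetinidol-(4α→6)]-catechin (target)
Conditions: H2 (1 atm), Pd(OH)2/C, THF/MeOH/H2O, rt; filtration, purification on Sephadex LH-20
Reagents that add atoms: none
Why: Catalytic hydrogenolysis should cleave all thirteen benzyl ethers under neutral conditions that leave the C2–O1 bonds, the interflavan bonds and every stereocentre intact.

**Compound list**

1 | 3,4-bis(benzyloxy)benzaldehyde | O=Cc1ccc(OCc2ccccc2)c(OCc2ccccc2)c1 | starting material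
2 | ethyl (E)-3-[3,4-bis(benzyloxy)phenyl]prop-2-enoate | CCOC(=O)/C=C/c1ccc(OCc2ccccc2)c(OCc2ccccc2)c1 | intermediate
3 | (E)-3-[3,4-bis(benzyloxy)phenyl]prop-2-en-1-ol | OC/C=C/c1ccc(OCc2ccccc2)c(OCc2ccccc2)c1 | intermediate
4 | [(2S,3S)-3-[3,4-bis(benzyloxy)phenyl]oxiran-2-yl]methanol | OC[C@@H]1O[C@H]1c1ccc(OCc2ccccc2)c(OCc2ccccc2)c1 | intermediate
5 | 3-(benzyloxy)phenol | Oc1cccc(OCc2ccccc2)c1 | starting material
6 | (2S,3R)-3-[3-(benzyloxy)phenoxy]-3-[3,4-bis(benzyloxy)phenyl]propane-1,2-diol | OC[C@H](O)[C@H](Oc1cccc(OCc2ccccc2)c1)c1ccc(OCc2ccccc2)c(OCc2ccccc2)c1 | intermediate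
7 | (4S)-4-[(R)-[3-(benzyloxy)phenoxy][3,4-bis(benzyloxy)phenyl]methyl]-2-phenyl-1,3-dioxolane, both acetal epimers | c1ccccc1C1OC[C@H](O1)[C@H](Oc1cccc(OCc2ccccc2)c1)c1ccc(OCc2ccccc2)c(OCc2ccccc2)c1 | intermediate
8 | (2S,3R)-2-(benzyloxy)-3-[3-(benzyloxy)phenoxy]-3-[3,4-bis(benzyloxy)phenyl]propan-1-ol | OC[C@H](OCc1ccccc1)[C@H](Oc1cccc(OCc2ccccc2)c1)c1ccc(OCc2ccccc2)c(OCc2ccccc2)c1 | intermediate
9 | (2R,3R)-2-(benzyloxy)-3-[3-(benzyloxy)phenoxy]-3-[3,4-bis(benzyloxy)phenyl]propanal | O=C[C@H](OCc1ccccc1)[C@H](Oc1cccc(OCc2ccccc2)c1)c1ccc(OCc2ccccc2)c(OCc2ccccc2)c1 | intermediate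
10 | (+)-catechin, (2R,3S)-2-(3,4-dihydroxyphenyl)chroman-3,5,7-triol | Oc1cc(O)c2c(c1)O[C@H](c1ccc(O)c(O)c1)[C@@H](O)C2 | starting material
11 | (2R,3S)-5,7-bis(benzyloxy)-2-[3,4-bis(benzyloxy)phenyl]chroman-3-ol | c1ccccc1COc1cc(OCc2ccccc2)c2c(c1)O[C@H](c1ccc(OCc3ccccc3)c(OCc3ccccc3)c1)[C@@H](O)C2 | intermediate
12 | (2R,3S)-3,5,7-tris(benzyloxy)-2-[3,4-bis(benzyloxy)phenyl]chroman | c1ccccc1COc1cc(OCc2ccccc2)c2c(c1)O[C@H](c1ccc(OCc3ccccc3)c(OCc3ccccc3)c1)[C@@H](OCc1ccccc1)C2 | intermediate
13 | (2R,3S)-3,5,7-tris(benzyloxy)-2-[3,4-bis(benzyloxy)phenyl]-8-bromochroman | c1ccccc1COc1cc(OCc2ccccc2)c2c(c1Br)O[C@H](c1ccc(OCc3ccccc3)c(OCc3ccccc3)c1)[C@@H](OCc1ccccc1)C2 | intermediate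
14 | (2R,3S)-3,7-bis(benzyloxy)-2-[3,4-bis(benzyloxy)phenyl]chroman-4-ol, 2,3-trans, both C4 epimers | OC1c2ccc(OCc3ccccc3)cc2O[C@H](c2ccc(OCc3ccccc3)c(OCc3ccccc3)c2)[C@H]1OCc1ccccc1 | intermediate (not isolated)
15 | 8-bromo-6-[(2R,3S,4S)-3,7-bis(benzyloxy)-2-[3,4-bis(benzyloxy)phenyl]chroman-4-yl] derivative of 12 | c1ccccc1COc1ccc2c(c1)O[C@H](c1ccc(OCc3ccccc3)c(OCc3ccccc3)c1)[C@@H](OCc1ccccc1)[C@@H]2c1c(OCc3ccccc3)c2c(c(Br)c1OCc1ccccc1)O[C@H](c1ccc(OCc3ccccc3)c(OCc3ccccc3)c1)[C@@H](OCc1ccccc1)C2 | intermediate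
16 | 8-lithio analogue of 15 | c1ccccc1COc1ccc2c(c1)O[C@H](c1ccc(OCc3ccccc3)c(OCc3ccccc3)c1)[C@@H](OCc1ccccc1)[C@@H]2c1c(OCc3ccccc3)c2c(c([Li])c1OCc1ccccc1)O[C@H](c1ccc(OCc3ccccc3)c(OCc3ccccc3)c1)[C@@H](OCc1ccccc1)C2 | intermediate (not isolated)
17 | 8-[(1RS,2S,3R)-2-(benzyloxy)-3-[3-(benzyloxy)phenoxy]-3-[3,4-bis(benzyloxy)phenyl]-1-hydroxypropyl] analogue of 15 | c1ccccc1COc1ccc2c(c1)O[C@H](c1ccc(OCc3ccccc3)c(OCc3ccccc3)c1)[C@@H](OCc1ccccc1)[C@@H]2c1c(OCc3ccccc3)c2c(c(C(O)[C@H](OCc3ccccc3)[C@H](Oc3cccc(OCc4ccccc4)c3)c3ccc(OCc4ccccc4)c(OCc4ccccc4)c3)c1OCc1ccccc1)O[C@H](c1ccc(OCc3ccccc3)c(OCc3ccccc3)c1)[C@@H](OCc1ccccc1)C2 | intermediate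
18 | trideca-O-benzyl ether of the target: (2R,3S)-penta-O-benzylcatechin bearing (2R,3S,4S)-3,7-bis(benzyloxy)-2-[3,4-bis(benzyloxy)phenyl]chroman-4-yl groups on C6 and C8 | c1ccccc1COc1ccc2c(c1)O[C@H](c1ccc(OCc3ccccc3)c(OCc3ccccc3)c1)[C@@H](OCc1ccccc1)[C@@H]2c1c(OCc3ccccc3)c2c(c([C@@H]3c4ccc(OCc5ccccc5)cc4O[C@H](c4ccc(OCc5ccccc5)c(OCc5ccccc5)c4)[C@H]3OCc3ccccc3)c1OCc1ccccc1)O[C@H](c1ccc(OCc3ccccc3)c(OCc3ccccc3)c1)[C@@H](OCc1ccccc1)C2 | intermediate
19 | fisetinidol-(4α→8)-[fisetinidol-(4α→6)]-catechin: (2R,3S)-catechin bearing (2R,3S,4S)-2-(3,4-dihydroxyphenyl)-3,7-dihydroxychroman-4-yl groups on C6 and C8 | Oc1ccc2c(c1)O[C@H](c1ccc(O)c(O)c1)[C@@H](O)[C@@H]2c1c(O)c2c(c([C@@H]3c4ccc(O)cc4O[C@H](c4ccc(O)c(O)c4)[C@H]3O)c1O)O[C@H](c1ccc(O)c(O)c1)[C@@H](O)C2 | target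

**Count and risks**

Total step count: 14. Longest linear sequence: 11 steps (steps 1–7, then 11–14).

Steps most likely to fail:

Step 11. The cation generated in the flask may be consumed by self-condensation or by attack on benzyl-ether rings before the hindered, bromine-flanked C6 of 13 captures it, and the facial selectivity at C4 may be poor. The fallback separates the two events and uses a purified, capped electrophile. It sets out from 9, which is cyclised alone (SnCl4, CH2Cl2, −78 °C, cold quench) to isolate the flavan-4-ol 14. This is acetylated (Ac2O, pyridine, DMAP) to the 4-acetate of 14 F1, and F1 is coupled with an excess of 13 under BF3·OEt2 (CH2Cl2, −78 to 0 °C). The fallback comes back to the route at 15.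

Step 12. The hindered aryllithium may act as a base: enolisation of the alpha-benzyloxy aldehyde with loss of the beta-aryloxide, or proton transfer that quenches the carbanion. The fallback replaces the aldehyde addition by acylation and reduction. It sets out from 9, which is oxidised (NaClO2, NaH2PO4, 2-methyl-2-butene, t-BuOH/H2O) to the carboxylic acid F2 and converted (MeNH(OMe)·HCl, EDC, N-methylmorpholine, CH2Cl2) into the N-methoxy-N-methylamide F3. The far less acidic amide is added to aryllithium 16 (from 15, t-BuLi, THF, −78 °C) to give the aryl ketone F4, which is reduced (NaBH4, THF/MeOH, 0 °C). The fallback comes back to the route at 17.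

Step 13. The open-chain C4 cation may lose H3 to an enol ether, suffer a 1,2-hydride shift towards the C3 oxygen, or close onto the wrong arene carbon before the desired capture. The fallback returns to the ring-first order of bond formation, in which the C4 cation sits inside a preformed pyran ring. It sets out from 15, which is debrominated (t-BuLi, THF, −78 °C; MeOH) to the C8-unsubstituted dimer F5. F5 is condensed with 9 under the conditions of step 11 (Me3SiOTf, 4 Å MS, CH2Cl2, −78 to −30 °C); 9 cyclises to 14 in the flask and its C4 cation is captured by C8, the only free ring-A position, anti to the C3 benzyloxy group. The fallback comes back to the route at 18.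

**Further compounds**

F1 | step 11 | 4-acetate of 14, (2R)-2,3-trans-3,7-bis(benzyloxy)-2-[3,4-bis(benzyloxy)phenyl]chroman-4-yl acetate, both C4 epimers | CC(=O)OC1c2ccc(OCc3ccccc3)cc2O[C@H](c2ccc(OCc3ccccc3)c(OCc3ccccc3)c2)[C@H]1OCc1ccccc1
F2 | step 12 | (2R,3R)-2-(benzyloxy)-3-[3-(benzyloxy)phenoxy]-3-[3,4-bis(benzyloxy)phenyl]propanoic acid | OC(=O)[C@H](OCc1ccccc1)[C@H](Oc1cccc(OCc2ccccc2)c1)c1ccc(OCc2ccccc2)c(OCc2ccccc2)c1
F3 | step 12 | (2R,3R)-2-(benzyloxy)-3-[3-(benzyloxy)phenoxy]-3-[3,4-bis(benzyloxy)phenyl]-N-methoxy-N-methylpropanamide | CON(C)C(=O)[C@H](OCc1ccccc1)[C@H](Oc1cccc(OCc2ccccc2)c1)c1ccc(OCc2ccccc2)c(OCc2ccccc2)c1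
F4 | step 12 | aryl ketone corresponding to 17 (C=O in place of the carbinol CH–OH) | c1ccccc1COc1ccc2c(c1)O[C@H](c1ccc(OCc3ccccc3)c(OCc3ccccc3)c1)[C@@H](OCc1ccccc1)[C@@H]2c1c(OCc3ccccc3)c2c(c(C(=O)[C@H](OCc3ccccc3)[C@H](Oc3cccc(OCc4ccccc4)c3)c3ccc(OCc4ccccc4)c(OCc4ccccc4)c3)c1OCc1ccccc1)O[C@H](c1ccc(OCc3ccccc3)c(OCc3ccccc3)c1)[C@@H](OCc1ccccc1)C2
F5 | step 13 | debrominated analogue of 15 (hydrogen on C8) | c1ccccc1COc1ccc2c(c1)O[C@H](c1ccc(OCc3ccccc3)c(OCc3ccccc3)c1)[C@@H](OCc1ccccc1)[C@@H]2c1c(OCc3ccccc3)c2c(cc1OCc1ccccc1)O[C@H](c1ccc(OCc3ccccc3)c(OCc3ccccc3)c1)[C@@H](OCc1ccccc1)C2
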